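Remark on the chemistry: the target has no stereocentre. Compounds 11, 12, 13 and 15 are racemic, and their single stereocentre disappears when ring A becomes aromatic. Compounds 1, 4 and 10 are taken as catalogue chemicals.

## Analysis of the target

The target 17 (C19H18O8) is a flavone: a benzo ring A fused through C4a–C8a to a 4-pyranone ring C (O1, C2, C3, C4=O), which carries the aryl ring B at C2. It has no stereocentre, no stereogenic axis and no double-bond geometry to set, so the problem is one of regiochemistry and of telling oxygen atoms apart. Ring A is pentasubstituted: four adjacent carbons are oxygenated, each in a different way (C6–OMe, C7–OMe, C8–OH, C8a–O1), C4a carries the carbonyl carbon, and only C5 bears hydrogen. There is no 5-hydroxyl, so chelation to the C4 carbonyl, the usual way of differentiating flavone oxygens, is not available; the free 8-OH must be distinguished from its methoxy neighbours by the way ring A is made. Ring B repeats the problem on a small scale: of three adjacent oxygens only the one at C3′ is free. The sensitive groups are the two electron-rich phenols (oxidation), the pyranone (ring opening by hard nucleophiles at C2, strong base) and the aryl methyl ethers (Lewis acids). The feature the route exploits is the segment C5(H)–C6(OMe)–C7(OMe)–C8(OH) of ring A. It is the imprint of a 2,3-dimethoxycyclobutenone derived from dimethyl squarate 10 (one CH, two enol ether carbons, one C=O). The two remaining ring A atoms, C4a and C8a, are the enol ether C=C bond of a 4-pyranone, so ring A can be annulated last onto intact rings C and B.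

## Retrosynthetic reasoning

**17 to 16.** The only protecting group is a benzyl ether on the C3′ oxygen of ring B. It is needed because the acylation that builds ring C and the ketene 14 of the key step do not tolerate a free phenol. It is removed last by hydrogenolysis, which touches nothing else. The 8-OH needs no protection, because the key step creates it.

**16 to 9 and 12 (key disconnection).** Ring A is cut at C4a–C5 and at C8–C8a. These two cuts leave rings C and B untouched in the stannylpyranone 9 and hand the whole C5–C6–C7–C8 segment, with both methoxy groups and the latent hydroxyl, to the four-membered ring of 12. All five substituents of ring A are then placed by connectivity and no oxygen has to be differentiated afterwards. The forward reaction has to join C4 of 12 to the stannylated carbon of 9 (C4a–C5, giving 13), open the cyclobutenone to the dienylketene 14, close C8–C8a by electrocyclization (15) and aromatize to 16.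

**12 to 11 to 10.** C5 of the target is at the CH oxidation level, so one carbonyl of the squarate 10 must be reduced before the coupling (11). Turning the hydroxyl into chloride (12) makes this carbon an electrophile for zerovalent palladium. The symmetry of 10 means the reduction has no regiochemistry to control.

**9 to 8.** The C–Sn bond is traced back to a C–I bond. The iodide is chosen because its position can be fixed by a building block rather than by substitution on the finished pyranone, where C3 and C5 would compete.

**8 to 3 and 5.** Ring C is cut at C2–C3 and at O1–C8a (flavone numbering). The iodinated four-carbon unit 5 supplies C3, C4, C4a (with iodine) and C8a. The acid 3, activated as 6, supplies C2 and ring B. The forward reaction is a C-acylation of the methyl ketone enolate of 5 followed by acid-induced closure of the enol oxygen onto the aminomethylene carbon (via 7).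

**5 to 4, and 3 to 1.** The iodine of 5 comes from α-iodination of the vinylogous amide 4, which has only one nucleophilic carbon. The benzyl ether of 3 comes from the phenolic acid 1.

## Alternatives that were turned down

**Alternative 1:** the textbook route, with ring C cut at O1–C2 and C2–C3.
- Forward key step: Claisen–Schmidt condensation of the ring A ketone 1-[3-(benzyloxy)-2-hydroxy-4,5-dimethoxyphenyl]ethanone A1 with 3-(benzyloxy)-4,5-dimethoxybenzaldehyde A2 to the 2′-hydroxychalcone A3, then oxidative cyclization and double debenzylation.
- The ring-forming step makes the two easiest bonds of the molecule. The real problem, the pentasubstituted ring A with a differentiated 8-oxygen, is left to the preparation of A1.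
- From a 2-hydroxy-4,5-dimethoxyphenyl ketone, A1 needs formylation at the one free ortho position between OH and OMe, Dakin oxidation beside an aryl ketone, and mono-benzylation of a catechol. These are three consecutive selectivity-dependent substitutions on a crowded ring.
- Its longest linear sequence is six steps against five here, it saves at most one step in total, and it carries two benzyl groups instead of one.
- The oxidative cyclization must also discriminate 6-endo closure (flavone) from 5-exo closure (aurone) on an electron-rich phenol.
- It is the route drawn first and offers nothing at the level of strategy.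

**Alternative 2:** ring C cut at C4–C4a, C3–C4 and O1–C2.
- Forward key step: a three-component carbonylative Sonogashira annulation of 2-(benzyloxy)-6-iodo-3,4-dimethoxyphenol A4 with 1-(benzyloxy)-5-ethynyl-2,3-dimethoxybenzene A5 under palladium catalysis.
- The step is convergent and forms three bonds, but A4 is again a fully oxygenated ring A. Its four adjacent oxygens (one free, one benzylated, two methylated) must be differentiated beforehand by stepwise aromatic chemistry, so the hard part is only moved.
- Oxidative addition into an iodide flanked by a phenoxide on an electron-rich ring is slow, so direct coupling without carbonyl insertion, followed by closure to a benzofuran, competes.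
- The ynone that does form can close 5-exo to the aurone.
- A5 costs one to two further steps from A2.

**Alternative 3:** the same ring A cut (C4a–C5 and C8–C8a) at the classical squarate oxidation level.
- Forward key step: halogen–metal exchange of 8 and 1,2-addition to 10 give the 4-hydroxycyclobutenone A6; thermal ring expansion gives the 5,8-dihydroxyflavone A7.
- Addition to squarates and thermolysis of 4-aryl- and 4-alkenyl-4-hydroxycyclobutenones are the best-precedented way to use a squarate, and the chloride 12 would not be needed.
- The carbinol carbon ends up as C5–OH, which the target lacks. A7 is a para-hydroquinone that oxidizes easily to the quinone.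
- Removing the 5-oxygen would take protection of the 8-OH, triflation of the chelated 5-OH and reduction: three steps that only correct the oxidation level.
- Reducing the squarate carbon before the coupling (10 to 11 to 12) puts C5 at the CH level from the start, at the price of a less precedented coupling.

Key step: step 7

## Route

Step 1
Reactants: 1 3-hydroxy-4,5-dimethoxybenzoic acid
Product: 3 3-(benzyloxy)-4,5-dimethoxybenzoic acid, via benzyl ester 2 (not isolated)
Conditions: BnBr (2.3 equiv), K2CO3 (2.5 equiv), DMF, 60 °C; then NaOH, MeOH–H2O, 60 °C; HCl to pH 2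
Reagents that add atoms: benzyl bromide, BrCc1ccccc1; sodium hydroxide, [Na+].[OH-]
Why: Williamson alkylation of the phenoxide and the carboxylate, then saponification of the benzyl ester in the same pot; the aryl benzyl ether is stable to hydroxide, so only the acid is released.

Step 2
Reactants: 4 (E)-4-(dimethylamino)but-3-en-2-one
Product: 5 (Z)-4-(dimethylamino)-3-iodobut-3-en-2-one
Conditions: N-iodosuccinimide (1.05 equiv), CH2Cl2, 0 °C
Reagents that add atoms: N-iodosuccinimide, O=C1CCC(=O)N1I
Why: Electrophilic α-iodination of an enaminone; the only nucleophilic carbon of 4 is C3, so the iodine that will mark C4a is placed without any regiochemical choice.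

Step 3
Reactants: 3 3-(benzyloxy)-4,5-dimethoxybenzoic acid; 5 (Z)-4-(dimethylamino)-3-iodobut-3-en-2-one
Product: 8 2-[3-(benzyloxy)-4,5-dimethoxyphenyl]-5-iodo-4H-pyran-4-one, via acid chloride 6 (not isolated), via iodo enaminodione 7 (not isolated)
Conditions: 3, (COCl)2, cat. DMF, CH2Cl2, 0 °C to rt, evaporate; 5 (2.1 equiv), LiN(SiMe3)2 (2.1 equiv), THF, −78 °C, then 6, −78 to −30 °C; then CF3CO2H, CH2Cl2, 0 °C to rt
Reagents that add atoms: oxalyl chloride, O=C(Cl)C(Cl)=O (its chlorine is carried by 6 and leaves again; 8 holds atoms of 3 and 5 only)
Why: Claisen-type C-acylation of the kinetic lithium enolate formed at the methyl group of the vinylogous amide 5, with the second equivalent of enolate taking up the acidic proton of the 1,3-dicarbonyl product; acid then induces 6-endo addition of the enol oxygen to the aminomethylene carbon and loss of dimethylamine (addition–elimination), which closes ring C with iodine fixed at the future C4a.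

Step 4
Reactants: 8 2-[3-(benzyloxy)-4,5-dimethoxyphenyl]-5-iodo-4H-pyran-4-one
Product: 9 2-[3-(benzyloxy)-4,5-dimethoxyphenyl]-5-(trimethylstannyl)-4H-pyran-4-one
Conditions: (Me3Sn)2 (1.3 equiv), Pd(PPh3)4 (5 mol %), 1,4-dioxane, 90 °C
Reagents that add atoms: hexamethylditin, C[Sn](C)(C)[Sn](C)(C)C
Why: Palladium-catalysed stannylation of an alkenyl iodide by a distannane (oxidative addition of zerovalent palladium into C–I, Sn–Sn transmetalation, reductive elimination); the excess of distannane keeps the product from coupling with unreacted 8.

Step 5
Reactants: 10 dimethyl squarate (3,4-dimethoxycyclobut-3-ene-1,2-dione)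
Product: 11 4-hydroxy-2,3-dimethoxycyclobut-2-en-1-one (racemic)
Conditions: LiAlH(OtBu)3 (1.05 equiv), THF, −78 to −40 °C; aqueous work-up at pH 7, 0 °C
Reagents that add atoms: none
Why: 1,2-Reduction of one carbonyl of a squarate ester by a bulky, mild alkoxyaluminium hydride; the product is a vinylogous ester and is reduced more slowly than 10, which should stop the reaction at the mono-alcohol.

Step 6
Reactants: 11 4-hydroxy-2,3-dimethoxycyclobut-2-en-1-one
Product: 12 4-chloro-2,3-dimethoxycyclobut-2-en-1-one (racemic)
Conditions: 1-chloro-N,N,2-trimethylprop-1-en-1-amine (1.1 equiv), CH2Cl2, 0 °C; solvent exchange to 1,4-dioxane, used at once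
Reagents that add atoms: 1-chloro-N,N,2-trimethylprop-1-en-1-amine, CC(C)=C(Cl)N(C)C
Why: Conversion of an alcohol into a chloride by an α-chloroenamine under neutral conditions: the alcohol adds to the keteniminium form and chloride displaces the resulting imidate at the α-keto carbon; no acid is set free, which matters because acid would ionize 11 or 12.

Step 7
Reactants: 9 2-[3-(benzyloxy)-4,5-dimethoxyphenyl]-5-(trimethylstannyl)-4H-pyran-4-one; 12 4-chloro-2,3-dimethoxycyclobut-2-en-1-one
Product: 16 2-[3-(benzyloxy)-4,5-dimethoxyphenyl]-8-hydroxy-6,7-dimethoxy-4H-chromen-4-one, via coupled cyclobutenone 13 (not isolated), via dienylketene 14 (not isolated), via dienone tautomer 15 (not isolated)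
Conditions: PdCl2(PhCN)2 (5 mol %), tri(2-furyl)phosphine (10 mol %), CuI (10 mol %), degassed 1,4-dioxane, 45 °C; then 100 °C; aq KF work-up
Reagents that add atoms: none
Why: Proposed new method: the closest known reaction type is the palladium-catalysed cross-coupling of 4-chlorocyclobut-2-enones with alkenyl- and heteroarylstannanes followed by thermal ring expansion to phenols, extended here to a 2,3-dialkoxy chloride and to the C5=C6 bond of a 4-pyranone as the alkene partner. Oxidative addition of zerovalent palladium into the activated C4–Cl bond of 12, tin-to-palladium transfer of the pyranonyl group of 9 (helped by CuI) and reductive elimination at the CH terminus should give 13 and with it the C4a–C5 bond. At 100 °C 13 undergoes reversible conrotatory 4π ring opening; only the dienylketene 14 with the pyranonyl group turned inward can react on, while the other isomer recloses to 13. Ring A is then closed by a thermal disrotatory 6π-electrocyclization of 14 that joins the ketene carbon to C6 of the pyranone (the C8–C8a bond), and the dienone 15 aromatizes by a proton shift from C8a to oxygen, which drives the cascade. The regiochemistry follows from connectivity: the ketene carbon becomes C8–OH, the two enol ether carbons become C7–OMe and C6–OMe, the former CHCl carbon becomes C5–H, and C6 of the pyranone is the only terminus that completes a six-membered, six-electron array (attack on the C4 carbonyl oxygen would need a seven-membered ring). No stereocentre survives; C4 of 13 and C8a of 15 are transient and racemic. The selectivity the step needs is coupling at C4 rather than C2 of the oxa-allyl palladium intermediate, which the lower hindrance of the CH terminus and the conjugated vinylogous ester product favour.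

Step 8
Reactants: 16 2-[3-(benzyloxy)-4,5-dimethoxyphenyl]-8-hydroxy-6,7-dimethoxy-4H-chromen-4-one
Product: 17 8-hydroxy-2-(3-hydroxy-4,5-dimethoxyphenyl)-6,7-dimethoxy-4H-chromen-4-one
Conditions: H2 (1 atm), Pd/C (10 wt % palladium on carbon), EtOAc–MeOH, rt
Reagents that add atoms: none
Why: Hydrogenolysis of the benzyl aryl ether over palladium; the cross-conjugated C2=C3 bond of a flavone is reduced much more slowly at 1 atm, and the methyl ethers and phenols are inert.

## Compound list

1 | 3-hydroxy-4,5-dimethoxybenzoic acid | OC(=O)c1cc(O)c(OC)c(OC)c1 | starting material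
2 | benzyl 3-(benzyloxy)-4,5-dimethoxybenzoate | O=C(OCc1ccccc1)c1cc(OCc2ccccc2)c(OC)c(OC)c1 | intermediate
3 | 3-(benzyloxy)-4,5-dimethoxybenzoic acid | OC(=O)c1cc(OCc2ccccc2)c(OC)c(OC)c1 | intermediate
4 | (E)-4-(dimethylamino)but-3-en-2-one | CC(=O)/C=C/N(C)C | starting material
5 | (Z)-4-(dimethylamino)-3-iodobut-3-en-2-one | CC(=O)/C(I)=C/N(C)C | intermediate
6 | 3-(benzyloxy)-4,5-dimethoxybenzoyl chloride | O=C(Cl)c1cc(OCc2ccccc2)c(OC)c(OC)c1 | intermediate
7 | (4Z)-1-[3-(benzyloxy)-4,5-dimethoxyphenyl]-5-(dimethylamino)-4-iodopent-4-ene-1,3-dione | CN(C)/C=C(\I)C(=O)CC(=O)c1cc(OCc2ccccc2)c(OC)c(OC)c1 | intermediate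
8 | 2-[3-(benzyloxy)-4,5-dimethoxyphenyl]-5-iodo-4H-pyran-4-one | O=c1cc(-c2cc(OCc3ccccc3)c(OC)c(OC)c2)occ1I | intermediate
9 | 2-[3-(benzyloxy)-4,5-dimethoxyphenyl]-5-(trimethylstannyl)-4H-pyran-4-one | O=c1cc(-c2cc(OCc3ccccc3)c(OC)c(OC)c2)occ1[Sn](C)(C)C | intermediate
10 | dimethyl squarate (3,4-dimethoxycyclobut-3-ene-1,2-dione) | COC1=C(OC)C(=O)C1=O | starting material
11 | 4-hydroxy-2,3-dimethoxycyclobut-2-en-1-one (racemic) | COC1=C(OC)C(O)C1=O | intermediate
12 | 4-chloro-2,3-dimethoxycyclobut-2-en-1-one (racemic) | COC1=C(OC)C(Cl)C1=O | intermediate
13 | 4-{6-[3-(benzyloxy)-4,5-dimethoxyphenyl]-4-oxo-4H-pyran-3-yl}-2,3-dimethoxycyclobut-2-en-1-one (racemic) | COC1=C(OC)C(c2coc(-c3cc(OCc4ccccc4)c(OC)c(OC)c3)cc2=O)C1=O | intermediate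
14 | (3E)-4-{6-[3-(benzyloxy)-4,5-dimethoxyphenyl]-4-oxo-4H-pyran-3-yl}-2,3-dimethoxybuta-1,3-dien-1-one | O=C=C(OC)/C(OC)=C\c1coc(-c2cc(OCc3ccccc3)c(OC)c(OC)c2)cc1=O | intermediate
15 | 2-[3-(benzyloxy)-4,5-dimethoxyphenyl]-6,7-dimethoxy-8aH-chromene-4,8-dione (racemic) | O=C1C(OC)=C(OC)C=C2C(=O)C=C(c3cc(OCc4ccccc4)c(OC)c(OC)c3)OC12 | intermediate
16 | 2-[3-(benzyloxy)-4,5-dimethoxyphenyl]-8-hydroxy-6,7-dimethoxy-4H-chromen-4-one | COc1cc(-c2cc(=O)c3cc(OC)c(OC)c(O)c3o2)cc(OCc2ccccc2)c1OC | intermediate
17 | 8-hydroxy-2-(3-hydroxy-4,5-dimethoxyphenyl)-6,7-dimethoxy-4H-chromen-4-one | COc1cc(-c2cc(=O)c3cc(OC)c(OC)c(O)c3o2)cc(O)c1OC | target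

## Step count and least certain steps

Total step count: 8. Longest linear sequence: 5 steps (1 to 3 to 8 to 9 to 16 to 17, or equally 4 to 5 to 8 to 9 to 16 to 17). The squarate branch (10 to 11 to 12) joins at step 7.

**Step 7 (key step, bears the label "Proposed new method").**
- The chloride 12 may ionize and lose its chlorine or a methyl group before oxidative addition.
- The α-stannyl enone 9 transmetalates slowly, so protodestannylation or homocoupling can overtake the cross-coupling.
- Coupling may occur at C2 instead of C4 of the oxa-allyl palladium intermediate.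
- The electrocyclization onto the pyranone C5=C6 bond may be slower than ketene dimerization or capture of the ketene by adventitious water.
- Fallback (known chemistry only): it sets out from 6 (made from 3 as in step 3) and comes back to the route at 17.
  - Ring A is made classically from commercial 1-(2-hydroxy-4,5-dimethoxyphenyl)ethanone F1.
  - Ortho-formylation at the only free position ortho to the phenol (hexamethylenetetramine, CF3CO2H, 80 °C) gives 3-acetyl-2-hydroxy-5,6-dimethoxybenzaldehyde F2.
  - Dakin oxidation (H2O2, NaOH, then acid) gives 1-(2,3-dihydroxy-4,5-dimethoxyphenyl)ethanone F3.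
  - Benzylation of the non-chelated hydroxyl (BnBr, 1.0 equiv, K2CO3, acetone) gives 1-[3-(benzyloxy)-2-hydroxy-4,5-dimethoxyphenyl]ethanone F4.
  - Acylation of F4 with 6 in pyridine gives 6-acetyl-2-(benzyloxy)-3,4-dimethoxyphenyl 3-(benzyloxy)-4,5-dimethoxybenzoate F5.
  - Baker–Venkataraman rearrangement (KOH, pyridine, 50 °C) gives 1-[3-(benzyloxy)-2-hydroxy-4,5-dimethoxyphenyl]-3-[3-(benzyloxy)-4,5-dimethoxyphenyl]propane-1,3-dione F6.
  - Cyclodehydration (H2SO4, AcOH) gives 8-(benzyloxy)-2-[3-(benzyloxy)-4,5-dimethoxyphenyl]-6,7-dimethoxy-4H-chromen-4-one F7, which the conditions of step 8 should convert into 17.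

**Step 6.**
- The C4–Cl bond of 12 is both α to a ketone and allylic to an enol ether. Ionization followed by demethylation of the oxocarbenium ion (collapse to a cyclobutenedione), or allylic transposition of chloride, may consume the compound during its formation or on warming.
- Fallback: it sets out from 11 and comes back to the route at 13 (and so at 16). The alcohol is acylated (ClCO2Me, pyridine, CH2Cl2, −20 °C) to 2,3-dimethoxy-4-oxocyclobut-2-en-1-yl methyl carbonate F8. F8 is ionized directly by zerovalent palladium (Pd2(dba)3, tri(2-furyl)phosphine, dioxane, 50 °C) in the presence of 9; the methoxide set free by decarboxylation activates the stannane. No halide has to be handled.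

**Step 3.**
- The enolate of 5 may be acylated on oxygen instead of carbon, acylated twice, or lose iodine by iodonium transfer under the acidic cyclization.
- Fallback: it sets out from 4 and 6 and comes back to the route at 8. The lithium enolate of iodine-free 4 is acylated with 6 to (4E)-1-[3-(benzyloxy)-4,5-dimethoxyphenyl]-5-(dimethylamino)pent-4-ene-1,3-dione F9. Iodine is then introduced and ring C closed in one operation by iodine-triggered cyclization (I2, CHCl3, rt), the reaction type that gives 3-iodochromones from 2-hydroxyaryl enaminones. This reverses the order of iodination and acylation, at the price of a possible competition between C4 and C2 of F9 for iodine.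

**Step 4.**
- Reductive loss of iodine, or Stille homocoupling of 8 with 9, may reduce the conversion to stannane.
- Fallback: it sets out from 8 and comes back to the route at 9. Iodine–magnesium exchange (iPrMgCl·LiCl, THF, −40 °C) gives {6-[3-(benzyloxy)-4,5-dimethoxyphenyl]-4-oxo-4H-pyran-3-yl}magnesium chloride F10, which is quenched with Me3SnCl. This is a polar organometallic route that needs no palladium.

## Further compounds

F1 | step 7 | 1-(2-hydroxy-4,5-dimethoxyphenyl)ethanone | CC(=O)c1cc(OC)c(OC)cc1O
F2 | step 7 | 3-acetyl-2-hydroxy-5,6-dimethoxybenzaldehyde | CC(=O)c1cc(OC)c(OC)c(C=O)c1O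
F3 | step 7 | 1-(2,3-dihydroxy-4,5-dimethoxyphenyl)ethanone | CC(=O)c1cc(OC)c(OC)c(O)c1O
F4 | step 7 | 1-[3-(benzyloxy)-2-hydroxy-4,5-dimethoxyphenyl]ethanone | CC(=O)c1cc(OC)c(OC)c(OCc2ccccc2)c1O
F5 | step 7 | 6-acetyl-2-(benzyloxy)-3,4-dimethoxyphenyl 3-(benzyloxy)-4,5-dimethoxybenzoate | CC(=O)c1cc(OC)c(OC)c(OCc2ccccc2)c1OC(=O)c1cc(OCc2ccccc2)c(OC)c(OC)c1
F6 | step 7 | 1-[3-(benzyloxy)-2-hydroxy-4,5-dimethoxyphenyl]-3-[3-(benzyloxy)-4,5-dimethoxyphenyl]propane-1,3-dione | O=C(CC(=O)c1cc(OCc2ccccc2)c(OC)c(OC)c1)c1cc(OC)c(OC)c(OCc2ccccc2)c1O
F7 | step 7 | 8-(benzyloxy)-2-[3-(benzyloxy)-4,5-dimethoxyphenyl]-6,7-dimethoxy-4H-chromen-4-one | COc1cc(-c2cc(=O)c3cc(OC)c(OC)c(OCc4ccccc4)c3o2)cc(OCc2ccccc2)c1OC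
F8 | step 6 | 2,3-dimethoxy-4-oxocyclobut-2-en-1-yl methyl carbonate (racemic) | COC(=O)OC1C(OC)=C(OC)C1=O
F9 | step 3 | (4E)-1-[3-(benzyloxy)-4,5-dimethoxyphenyl]-5-(dimethylamino)pent-4-ene-1,3-dione | CN(C)/C=C/C(=O)CC(=O)c1cc(OCc2ccccc2)c(OC)c(OC)c1
F10 | step 4 | {6-[3-(benzyloxy)-4,5-dimethoxyphenyl]-4-oxo-4H-pyran-3-yl}magnesium chloride | O=c1cc(-c2cc(OCc3ccccc3)c(OC)c(OC)c2)occ1[Mg]Cl
A1 | alternative 1 | 1-[3-(benzyloxy)-2-hydroxy-4,5-dimethoxyphenyl]ethanone | CC(=O)c1cc(OC)c(OC)c(OCc2ccccc2)c1O
A2 | alternative 1 | 3-(benzyloxy)-4,5-dimethoxybenzaldehyde | O=Cc1cc(OCc2ccccc2)c(OC)c(OC)c1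
A3 | alternative 1 | (E)-1-[3-(benzyloxy)-2-hydroxy-4,5-dimethoxyphenyl]-3-[3-(benzyloxy)-4,5-dimethoxyphenyl]prop-2-en-1-one | O=C(/C=C/c1cc(OCc2ccccc2)c(OC)c(OC)c1)c1cc(OC)c(OC)c(OCc2ccccc2)c1O
A4 | alternative 2 | 2-(benzyloxy)-6-iodo-3,4-dimethoxyphenol | Oc1c(I)cc(OC)c(OC)c1OCc1ccccc1
A5 | alternative 2 | 1-(benzyloxy)-5-ethynyl-2,3-dimethoxybenzene | C#Cc1cc(OCc2ccccc2)c(OC)c(OC)c1
A6 | alternative 3 | 4-{6-[3-(benzyloxy)-4,5-dimethoxyphenyl]-4-oxo-4H-pyran-3-yl}-4-hydroxy-2,3-dimethoxycyclobut-2-en-1-one (racemic) | COC1=C(OC)C(O)(c2coc(-c3cc(OCc4ccccc4)c(OC)c(OC)c3)cc2=O)C1=O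
A7 | alternative 3 | 2-[3-(benzyloxy)-4,5-dimethoxyphenyl]-5,8-dihydroxy-6,7-dimethoxy-4H-chromen-4-one | COc1cc(-c2cc(=O)c3c(O)c(OC)c(OC)c(O)c3o2)cc(OCc2ccccc2)c1OC
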